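## Retrosynthetic overview

1. Target 19 is epicatechin-(4β→8)-epicatechin 3-O-gallate-(4β→8)-epicatechin 3-O-gallate (all units 2R,3R, both C4 aryl groups trans to the C3 oxygen); it is traced back to its octadeca-O-benzyl ether 18, with hydrogenolysis last.
2. Ring C of the middle unit is cut at C4a–C4 and C2–C3. This gives an E aryl 2-oxadiene cation C4a=C8a–O1=C2 (ring B on C2, top unit on C8), released from N,O-acetal 9, and the C3=C4 bond of the (Z)-enol gallate 15 on C8 of the bottom unit. One cationic [4+2] builds ring C with C2, C3 and C4, brings in the middle gallate and joins the two halves.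
3. Enabling feature: ring A of the middle unit is a phloroglucinol ring whose only free carbon ortho to O1 is C4a (between O1 and O5, para to O7; C8 is blocked by the top unit). C2 carries the para-oxygenated ring B, and C4 is benzylic to the 2,4,6-trioxygenated ring A of the bottom unit, so an oxocarbenium ion at C2 and a cation at C4 are both well stabilised.
4. 9 comes from phenol 5 (C4 arylation of the epicatechin electrophile 3 with phenol 4) and aldehyde 6; 15 comes from protected epicatechin gallate 11 by C8 bromination, alkynylation and Z-selective addition of acid 10.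
5. Ring order: all rings of the top and bottom units come from (−)-epicatechin 1, ring A of the middle unit from 4 and its ring B from 6; ring C of the middle unit is the only ring formed, in step 11.

Key step: step 11

Remark: the acetal-type carbon of 8 and 9 forms without control (both epimers; the N1-benzotriazolyl isomer is drawn). This is of no consequence because that carbon becomes planar in step 11.

## Route

Step 1
Reactants: 1 (−)-epicatechin
Product: 2 5,7,3',4'-tetra-O-benzyl-(−)-epicatechin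
Conditions: BnBr (4.4 equiv), K2CO3, DMF, 0 °C to rt
Reagents that add atoms: benzyl bromide, `BrCc1ccccc1`
Why: Williamson etherification; carbonate deprotonates only the four phenols, so the secondary 3-OH stays free and C2 and C3 are untouched.

Step 2
Reactants: 2 5,7,3',4'-tetra-O-benzyl-(−)-epicatechin
Product: 3 5,7,3',4'-tetra-O-benzyl-4β-(2-ethoxyethoxy)epicatechin
Conditions: DDQ (2 equiv), 2-ethoxyethanol (5 equiv), CH2Cl2, rt
Reagents that add atoms: 2-ethoxyethanol, `CCOCCO`
Why: DDQ-mediated benzylic oxidation (hydride abstraction at C4, activated by the trioxygenated ring A); the alcohol should add trans to the 3-OH (4β), at a centre that is ionised again in step 3.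

Step 3
Reactants: 3 5,7,3',4'-tetra-O-benzyl-4β-(2-ethoxyethoxy)epicatechin; 4 3,5-bis(benzyloxy)phenol (4 equiv)
Product: 5 2-(5,7,3',4'-tetra-O-benzylepicatechin-4β-yl)-3,5-bis(benzyloxy)phenol
Conditions: TMSOTf (0.2 equiv), 4 Å MS, CH2Cl2, −78 °C
Reagents that add atoms: none
Why: Lewis acid-promoted Friedel–Crafts C4 arylation through the flavan C4 cation; attack anti to the axial C3 oxygen should set C4 of the top unit as 4β (3,4-trans), as in 4→8 couplings, and the carbon between OH and OBn (two of three sites, less hindered than the carbon between two benzyloxy groups) should be preferred, the same bias that favours C8 over C6 in flavan nucleophiles.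

Step 4
Reactants: 6 3,4-bis(benzyloxy)benzaldehyde
Product: 8 1-[chloro(3,4-bis(benzyloxy)phenyl)methyl]-1H-benzotriazole (racemic), via hemiaminal 7 (not isolated)
Conditions: 1H-benzotriazole (1.0 equiv), toluene, rt; then SOCl2 (1.3 equiv), 0 °C to rt
Reagents that add atoms: 1H-benzotriazole, `c1ccc2[nH]nnc2c1`; thionyl chloride, `O=S(Cl)Cl`
Why: the aldehyde–benzotriazole hemiaminal is deoxychlorinated by thionyl chloride to the 1-(α-chloroalkyl)benzotriazole, a known conversion for aromatic aldehydes; the new centre is racemic and is planarised later.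

Step 5
Reactants: 5 2-(5,7,3',4'-tetra-O-benzylepicatechin-4β-yl)-3,5-bis(benzyloxy)phenol; 8 1-[chloro(3,4-bis(benzyloxy)phenyl)methyl]-1H-benzotriazole (1.3 equiv)
Product: 9 1-{[2-(5,7,3',4'-tetra-O-benzylepicatechin-4β-yl)-3,5-bis(benzyloxy)phenoxy][3,4-bis(benzyloxy)phenyl]methyl}-1H-benzotriazole (both epimers at the acetal carbon)
Conditions: Cs2CO3 (1.5 equiv), DMF, 0 °C to rt
Reagents that add atoms: none
Why: Williamson-type O-alkylation of the caesium phenoxide by the readily ionised α-chloroalkylbenzotriazole (known for phenoxides and 1-(α-chloroalkyl)benzotriazoles); carbonate does not deprotonate the secondary 3-OH, and both acetal epimers converge in step 11.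

Step 6
Reactants: 2 5,7,3',4'-tetra-O-benzyl-(−)-epicatechin; 10 3,4,5-tris(benzyloxy)benzoic acid (1.2 equiv)
Product: 11 5,7,3',4'-tetra-O-benzyl-(−)-epicatechin 3-O-[3,4,5-tris(benzyloxy)benzoate]
Conditions: DCC, DMAP, CH2Cl2, rt
Reagents that add atoms: none
Why: Steglich esterification of the axial 3-OH; the C3–O bond is not broken, so the configuration is retained.

Step 7
Reactants: 11 5,7,3',4'-tetra-O-benzyl-(−)-epicatechin 3-O-[3,4,5-tris(benzyloxy)benzoate]
Product: 12 8-bromo-5,7,3',4'-tetra-O-benzyl-(−)-epicatechin 3-O-[3,4,5-tris(benzyloxy)benzoate]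
Conditions: NBS (1.05 equiv), CH2Cl2, −78 to 0 °C
Reagents that add atoms: N-bromosuccinimide, `O=C1CCC(=O)N1Br`
Why: electrophilic aromatic bromination at C8, the most reactive and least hindered carbon of ring A in 3-O-acylated tetra-O-benzyl flavan-3-ols; the catechol and galloyl rings are less activated.

Step 8
Reactants: 12 8-bromo-5,7,3',4'-tetra-O-benzyl-(−)-epicatechin 3-O-[3,4,5-tris(benzyloxy)benzoate]
Product: 13 8-[(trimethylsilyl)ethynyl]-5,7,3',4'-tetra-O-benzyl-(−)-epicatechin 3-O-[3,4,5-tris(benzyloxy)benzoate]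
Conditions: trimethylsilylacetylene, PdCl2(PhCN)2 (5 mol %), P(t-Bu)3·HBF4 (10 mol %), CuI (5 mol %), i-Pr2NH, dioxane, 50 °C
Reagents that add atoms: trimethylsilylacetylene, `C#C[Si](C)(C)C`
Why: Sonogashira coupling; the bulky electron-rich phosphine should allow oxidative addition into the hindered, di-ortho-oxygenated aryl bromide.

Step 9
Reactants: 13 8-[(trimethylsilyl)ethynyl]-5,7,3',4'-tetra-O-benzyl-(−)-epicatechin 3-O-[3,4,5-tris(benzyloxy)benzoate]
Product: 14 8-ethynyl-5,7,3',4'-tetra-O-benzyl-(−)-epicatechin 3-O-[3,4,5-tris(benzyloxy)benzoate]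
Conditions: K2CO3 (0.2 equiv), MeOH/THF, 0 °C, 30 min
Reagents that add atoms: none
Why: base-catalysed methanolysis of the C(sp)–Si bond should be much faster at 0 °C than transesterification of the hindered, electron-rich aryl ester.

Step 10
Reactants: 14 8-ethynyl-5,7,3',4'-tetra-O-benzyl-(−)-epicatechin 3-O-[3,4,5-tris(benzyloxy)benzoate]; 10 3,4,5-tris(benzyloxy)benzoic acid (1.2 equiv)
Product: 15 8-[(Z)-2-{[3,4,5-tris(benzyloxy)benzoyl]oxy}ethenyl]-5,7,3',4'-tetra-O-benzyl-(−)-epicatechin 3-O-[3,4,5-tris(benzyloxy)benzoate]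
Conditions: [RuCl2(p-cymene)]2 (2.5 mol %), P(4-ClC6H4)3 (6 mol %), DMAP (10 mol %), toluene, 60 °C
Reagents that add atoms: none
Why: ruthenium-catalysed anti-Markovnikov hydro-acyloxylation of a terminal alkyne through a ruthenium vinylidene; the carboxylate adds to the vinylidene α-carbon and protonolysis should give the (Z)-enol ester, as known for aryl alkynes and benzoic acids.

Step 11
Reactants: 9 N,O-acetal of the top half; 15 (Z)-enol gallate of the bottom half (1.5 equiv)
Product: 18 octadeca-O-benzyl ether of the target (protected trimer with free 3-OH on the top unit), via oxocarbenium ion 16 (not isolated), via benzylic cation 17 (not isolated)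
Conditions: ZnBr2 (2 equiv), 4 Å MS, CH2Cl2, −40 to 0 °C, slow addition of 9 to 15 and ZnBr2
Reagents that add atoms: none
Why: Proposed new method: ZnBr2 ionises the C–N bond of 9 to the E oxocarbenium ion 16 (an aryl 2-oxadiene cation, C4a=C8a–O1=C2), C2 of which adds to C3 of the styrene-type enol gallate 15 to give the 2,4,6-trioxygenated benzylic cation 17, and the free ortho carbon C4a then closes ring C onto C4 by a 6-endo Friedel–Crafts attack, that is a stepwise cationic [4+2] whose closest known relatives are the SnCl4-promoted oxa-Povarov reaction of phenol-derived mixed acetals with styrenes and the ZnBr2-promoted tetrahydroquinoline synthesis from N-(α-aminoalkyl)benzotriazoles and alkenes. The regiochemistry (C2 to C3 and not to C4) is secured by ring A of the bottom unit, whose three oxygens stabilise a cation at C4 far better than the acyloxy group could at C3, and closure can only take place at C4a because C8 carries the top unit. The 2,3-cis relation is expected from an endo approach of the Z alkene with both of its substituents under the oxadiene, as found for cis alkenes in Povarov reactions, which places the gallate cis to the outward-pointing ring B of the E oxocarbenium ion. C4 is set trans to the C3 ester because the galloyl carbonyl bridges cation 17 as a 1,3-dioxolan-2-ylium ion that C4a opens from the opposite face, and the resulting 3,4-trans diaxial arrangement also avoids peri strain with the 5-benzyloxy group. The absolute sense at C2 and C3 has to come from the top unit on C8, whose ring A with its 5-benzyloxy group is expected to sit against one face of the cationic O1=C2 unit so that 15 adds to the other; this facial selectivity is the least secure element of the step. Benzotriazolide takes up the proton set free on rearomatisation, so that no strong acid builds up that could cleave the acid-labile C4–aryl bonds.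

Step 12
Reactants: 18 octadeca-O-benzyl ether of the target
Product: 19 epicatechin-(4β→8)-epicatechin 3-O-gallate-(4β→8)-epicatechin 3-O-gallate (CNP0279403.1)
Conditions: H2 (1 atm), Pd(OH)2/C, THF/MeOH/H2O, rt
Reagents that add atoms: none
Why: hydrogenolysis of the eighteen aryl benzyl ethers, as used for benzylated procyanidin gallates; the gallate esters, the ring C ethers and the C4–aryl bonds should survive and no stereocentre is touched.

## Compound list

1 | (−)-epicatechin, (2R,3R) | `O[C@@H]1Cc2c(O)cc(O)cc2O[C@@H]1c1ccc(O)c(O)c1` | starting material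
2 | 5,7,3',4'-tetra-O-benzyl-(−)-epicatechin | `O[C@@H]1Cc2c(OCc9ccccc9)cc(OCc9ccccc9)cc2O[C@@H]1c1ccc(OCc9ccccc9)c(OCc9ccccc9)c1` | intermediate
3 | 5,7,3',4'-tetra-O-benzyl-4β-(2-ethoxyethoxy)epicatechin (4-alkoxy trans to 3-OH) | `CCOCCO[C@H]1c2c(OCc9ccccc9)cc(OCc9ccccc9)cc2O[C@H](c2ccc(OCc9ccccc9)c(OCc9ccccc9)c2)[C@@H]1O` | intermediate
4 | 3,5-bis(benzyloxy)phenol | `Oc1cc(OCc2ccccc2)cc(OCc2ccccc2)c1` | starting material
5 | 2-(5,7,3',4'-tetra-O-benzylepicatechin-4β-yl)-3,5-bis(benzyloxy)phenol (aryl at C4 trans to 3-OH) | `Oc1cc(OCc9ccccc9)cc(OCc9ccccc9)c1[C@H]1c2c(OCc9ccccc9)cc(OCc9ccccc9)cc2O[C@H](c2ccc(OCc9ccccc9)c(OCc9ccccc9)c2)[C@@H]1O` | intermediate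
6 | 3,4-bis(benzyloxy)benzaldehyde | `O=Cc1ccc(OCc2ccccc2)c(OCc2ccccc2)c1` | starting material
7 | (1H-benzotriazol-1-yl)[3,4-bis(benzyloxy)phenyl]methanol (hemiaminal, racemic, not isolated) | `OC(c1ccc(OCc2ccccc2)c(OCc2ccccc2)c1)n1nnc2ccccc21` | intermediate
8 | 1-[chloro(3,4-bis(benzyloxy)phenyl)methyl]-1H-benzotriazole (racemic) | `ClC(c1ccc(OCc2ccccc2)c(OCc2ccccc2)c1)n1nnc2ccccc21` | intermediate
9 | 1-{[2-(5,7,3',4'-tetra-O-benzylepicatechin-4β-yl)-3,5-bis(benzyloxy)phenoxy][3,4-bis(benzyloxy)phenyl]methyl}-1H-benzotriazole (both epimers at the acetal carbon) | `c1ccc2c(c1)nnn2C(Oc1cc(OCc9ccccc9)cc(OCc9ccccc9)c1[C@H]1c2c(OCc9ccccc9)cc(OCc9ccccc9)cc2O[C@H](c2ccc(OCc9ccccc9)c(OCc9ccccc9)c2)[C@@H]1O)c1ccc(OCc9ccccc9)c(OCc9ccccc9)c1` | intermediate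
10 | 3,4,5-tris(benzyloxy)benzoic acid | `OC(=O)c1cc(OCc2ccccc2)c(OCc2ccccc2)c(OCc2ccccc2)c1` | starting material
11 | 5,7,3',4'-tetra-O-benzyl-(−)-epicatechin 3-O-[3,4,5-tris(benzyloxy)benzoate] | `O=C(O[C@@H]1Cc2c(OCc9ccccc9)cc(OCc9ccccc9)cc2O[C@@H]1c1ccc(OCc9ccccc9)c(OCc9ccccc9)c1)c1cc(OCc9ccccc9)c(OCc9ccccc9)c(OCc9ccccc9)c1` | intermediate
12 | 8-bromo derivative of 11 | `O=C(O[C@@H]1Cc2c(OCc9ccccc9)cc(OCc9ccccc9)c(Br)c2O[C@@H]1c1ccc(OCc9ccccc9)c(OCc9ccccc9)c1)c1cc(OCc9ccccc9)c(OCc9ccccc9)c(OCc9ccccc9)c1` | intermediate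
13 | 8-[(trimethylsilyl)ethynyl] derivative of 11 | `O=C(O[C@@H]1Cc2c(OCc9ccccc9)cc(OCc9ccccc9)c(C#C[Si](C)(C)C)c2O[C@@H]1c1ccc(OCc9ccccc9)c(OCc9ccccc9)c1)c1cc(OCc9ccccc9)c(OCc9ccccc9)c(OCc9ccccc9)c1` | intermediate
14 | 8-ethynyl derivative of 11 | `O=C(O[C@@H]1Cc2c(OCc9ccccc9)cc(OCc9ccccc9)c(C#C)c2O[C@@H]1c1ccc(OCc9ccccc9)c(OCc9ccccc9)c1)c1cc(OCc9ccccc9)c(OCc9ccccc9)c(OCc9ccccc9)c1` | intermediate
15 | 8-[(Z)-2-{[3,4,5-tris(benzyloxy)benzoyl]oxy}ethenyl] derivative of 11 | `O=C(O[C@@H]1Cc2c(OCc9ccccc9)cc(OCc9ccccc9)c(/C=C\OC(=O)c3cc(OCc9ccccc9)c(OCc9ccccc9)c(OCc9ccccc9)c3)c2O[C@@H]1c1ccc(OCc9ccccc9)c(OCc9ccccc9)c1)c1cc(OCc9ccccc9)c(OCc9ccccc9)c(OCc9ccccc9)c1` | intermediate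
16 | E O-aryl oxocarbenium ion formed from 9 by loss of benzotriazolide (not isolated) | `C(=[O+]/c1cc(OCc9ccccc9)cc(OCc9ccccc9)c1[C@H]1c2c(OCc9ccccc9)cc(OCc9ccccc9)cc2O[C@H](c2ccc(OCc9ccccc9)c(OCc9ccccc9)c2)[C@@H]1O)\c1ccc(OCc9ccccc9)c(OCc9ccccc9)c1` | intermediate
17 | C4 benzylic cation after C2–C3 bond formation, C2 and C3 configured as in 18 (also present as its galloyl-bridged 1,3-dioxolan-2-ylium form; not isolated) | `O=C(O[C@H]([CH+]c2c(OCc9ccccc9)cc(OCc9ccccc9)c3c2O[C@H](c2ccc(OCc9ccccc9)c(OCc9ccccc9)c2)[C@H](OC(=O)c2cc(OCc9ccccc9)c(OCc9ccccc9)c(OCc9ccccc9)c2)C3)[C@H](Oc2cc(OCc9ccccc9)cc(OCc9ccccc9)c2[C@H]2c3c(OCc9ccccc9)cc(OCc9ccccc9)cc3O[C@H](c3ccc(OCc9ccccc9)c(OCc9ccccc9)c3)[C@@H]2O)c2ccc(OCc9ccccc9)c(OCc9ccccc9)c2)c2cc(OCc9ccccc9)c(OCc9ccccc9)c(OCc9ccccc9)c2` | intermediate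
18 | octadeca-O-benzyl ether of the target: tetra-O-benzylepicatechin-(4β→8)-[tetra-O-benzylepicatechin 3-O-(tri-O-benzylgallate)]-(4β→8)-[tetra-O-benzylepicatechin 3-O-(tri-O-benzylgallate)], top 3-OH free | `O=C(O[C@@H]1[C@@H](c2c(OCc9ccccc9)cc(OCc9ccccc9)c3c2O[C@H](c2ccc(OCc9ccccc9)c(OCc9ccccc9)c2)[C@H](OC(=O)c2cc(OCc9ccccc9)c(OCc9ccccc9)c(OCc9ccccc9)c2)C3)c2c(OCc9ccccc9)cc(OCc9ccccc9)c([C@H]3c4c(OCc9ccccc9)cc(OCc9ccccc9)cc4O[C@H](c4ccc(OCc9ccccc9)c(OCc9ccccc9)c4)[C@@H]3O)c2O[C@@H]1c1ccc(OCc9ccccc9)c(OCc9ccccc9)c1)c1cc(OCc9ccccc9)c(OCc9ccccc9)c(OCc9ccccc9)c1` | intermediate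
19 | epicatechin-(4β→8)-epicatechin 3-O-gallate-(4β→8)-epicatechin 3-O-gallate (CNP0279403.1) | `O=C(O[C@@H]1[C@@H](c2c(O)cc(O)c3c2O[C@H](c2ccc(O)c(O)c2)[C@H](OC(=O)c2cc(O)c(O)c(O)c2)C3)c2c(O)cc(O)c([C@H]3c4c(O)cc(O)cc4O[C@H](c4ccc(O)c(O)c4)[C@@H]3O)c2O[C@@H]1c1ccc(O)c(O)c1)c1cc(O)c(O)c(O)c1` | target

## Step count and risks

Total step count: 12. Longest linear sequence: 8 steps (1, 6, 7, 8, 9, 10, 11, 12).

Steps most likely to fail:

1. Step 11 (Proposed new method). The cycloaddition may fail through poor π-facial selectivity at the oxocarbenium carbon (which would give the 2S,3S,4R middle unit), through an exo approach (2,3-trans), or through interception of cation 16 by nucleophilic ring A carbons (oligomerisation). The fallback uses the classical C4–C8 couplings, sets out from 11 and 3, and comes back at 18. Treatment of 11 with DDQ and 2-ethoxyethanol in CH2Cl2 would give 5,7,3',4'-tetra-O-benzyl-4β-(2-ethoxyethoxy)epicatechin 3-O-[3,4,5-tris(benzyloxy)benzoate] F1. TMSOTf-mediated coupling of F1 with an excess of 11 at −78 °C would give the protected dimer, tetra-O-benzylepicatechin 3-O-(tri-O-benzylgallate)-(4β→8)-tetra-O-benzylepicatechin 3-O-(tri-O-benzylgallate) F2, with 3,4-trans selectivity through anchimeric assistance of the gallate. A second TMSOTf-mediated coupling of electrophile 3 with an excess of F2, through C8 of its upper unit, would then give 18.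

2. Step 10. The ruthenium-catalysed addition may fail through slow vinylidene formation at the hindered alkyne, Markovnikov addition, or Z to E isomerisation of the enol ester. The fallback sets out from 14 and 10 and comes back at 15. Trans-hydroboration of 14 with pinacolborane ([Rh(cod)Cl]2, P(i-Pr)3, Et3N, cyclohexane, rt) would give the (Z)-alkenylboronate, 8-[(Z)-2-(4,4,5,5-tetramethyl-1,3,2-dioxaborolan-2-yl)ethenyl]-5,7,3',4'-tetra-O-benzyl-(−)-epicatechin 3-O-[3,4,5-tris(benzyloxy)benzoate] F3. A Chan–Lam-type coupling of F3 with acid 10 (Cu(OAc)2, Et3N, 4 Å MS, CH2Cl2, air) would give 15 with retention of the double-bond geometry.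

3. Step 3. The arylation may go astray through attack at the carbon between the two benzyloxy groups (para to the hydroxyl) or through double alkylation of the phenol. The fallback sets out from 4 and 3 and comes back at 5. Phenol 4 would be converted with EtMgBr in CH2Cl2/Et2O into bromomagnesium 3,5-bis(benzyloxy)phenoxide F4, which would be treated with 3. Coordination of magnesium to the departing 2-ethoxyethoxy oxygen should deliver C4 to the ortho carbon only (chelation-directed ortho-alkylation of a metal phenoxide), giving 5.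

## Further compounds

F1 | step 11 | 5,7,3',4'-tetra-O-benzyl-4β-(2-ethoxyethoxy)epicatechin 3-O-[3,4,5-tris(benzyloxy)benzoate] | `CCOCCO[C@H]1c2c(OCc9ccccc9)cc(OCc9ccccc9)cc2O[C@H](c2ccc(OCc9ccccc9)c(OCc9ccccc9)c2)[C@@H]1OC(=O)c1cc(OCc9ccccc9)c(OCc9ccccc9)c(OCc9ccccc9)c1`
F2 | step 11 | tetra-O-benzylepicatechin 3-O-(tri-O-benzylgallate)-(4β→8)-tetra-O-benzylepicatechin 3-O-(tri-O-benzylgallate) | `O=C(O[C@@H]1[C@@H](c2c(OCc9ccccc9)cc(OCc9ccccc9)c3c2O[C@H](c2ccc(OCc9ccccc9)c(OCc9ccccc9)c2)[C@H](OC(=O)c2cc(OCc9ccccc9)c(OCc9ccccc9)c(OCc9ccccc9)c2)C3)c2c(OCc9ccccc9)cc(OCc9ccccc9)cc2O[C@@H]1c1ccc(OCc9ccccc9)c(OCc9ccccc9)c1)c1cc(OCc9ccccc9)c(OCc9ccccc9)c(OCc9ccccc9)c1`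
F3 | step 10 | 8-[(Z)-2-(4,4,5,5-tetramethyl-1,3,2-dioxaborolan-2-yl)ethenyl]-5,7,3',4'-tetra-O-benzyl-(−)-epicatechin 3-O-[3,4,5-tris(benzyloxy)benzoate] | `O=C(O[C@@H]1Cc2c(OCc9ccccc9)cc(OCc9ccccc9)c(/C=C\B3OC(C)(C)C(C)(C)O3)c2O[C@@H]1c1ccc(OCc9ccccc9)c(OCc9ccccc9)c1)c1cc(OCc9ccccc9)c(OCc9ccccc9)c(OCc9ccccc9)c1`
F4 | step 3 | bromomagnesium 3,5-bis(benzyloxy)phenoxide | `[O-]c1cc(OCc2ccccc2)cc(OCc2ccccc2)c1.[Mg+2].[Br-]`
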